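The easy step comes first: the last two midnight readings of target, 25.3 % and 25.0 %, differ by 0.3 percentage points, about the scatter, so the midnight readings show no gain of target after 20.0 h.

| flask | substrate | transfer agent | solid reagent | initiator | remark | time |
|---|---|---|---|---|---|---|
| midnight | 0.10 M | 0.015 M | 1.2 equiv | 15 mol% | run made earlier |  |
| spring | 0.10 M | 0.060 M | 1.2 equiv | 15 mol% | run made earlier |  |
| flask | 0.10 M | 0.0300 M | 1.20 equiv | 15 mol% |  | 40 h |

- midnight (time / h: target / %): 2.50: 2.3; 4.00: 4.9; 8.00: 10.3; 12.0: 21.7; 20.0: 25.3; 30.0: 25.0
- spring (time / h: target / %): 5.00: 1.9; 10.0: 3.4; 15.0: 5.6; 20.0: 8.1; 25.0: 14.3; 30.0: 15.1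

(readings scatter by 0.3 percentage points)

- solid, in amounts per volume of the solution: solid reagent
- what was read earlier has a scatter of 0.3 percentage points, one standard deviation
- at the start none of the solid reagent is in solution
- partner is what solid reagent becomes in solution

- alpha: doubling the solubility of the solid reagent, all else as stated
- eta: doubling the dissolution coefficient of the solid reagent, all else as stated

- target at 40 h, in percent of the substrate charged
- concentration of partner in solution at 4.0 h, in percent of saturation
- the change that raises the amount of target at 40 h, in percent of the substrate charged most ("none" if none brings more than 2 percentage points) (alpha / eta / none)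
- amount of target at 40 h, in percent of the substrate charged, after eta

Both runs can be followed in slow motion. In the first hours target creeps, with the midnight run at 4.9 % after 4.00 h. In the middle comes a burst, for the midnight run gains 11 points between 8.00 h and 12.0 h, twice the gain of the equal span before it, and the spring run shows its own burst later, between 20.0 h and 25.0 h. At the end of the midnight run target stands still, and the spring run gains less in its last span than in the span before. The asked 40 h lies later than the last reading of either run, so the reckoning here takes the flask as a plateau, and setting the last reading of one run against the last reading of the other takes the clock out of the reckoning: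

n = ln(25.0 % / 15.1 %) / ln(0.060 M / 0.015 M) = 0.364

This n is the stop exponent: the logarithm of the ratio of two last readings of target, each taken as a plateau, divided by the logarithm of the inverse ratio of the two c(transfer agent), with the other charges equal. It is a reading, and a slightly uncertain one, because the spring run still gained 0.8 points in its last span, more than the scatter. Carried from the midnight run to c(transfer agent) = 0.0300 M, it gives my own estimate:

plateau = 25.0 % × (0.015 M / 0.0300 M)^n = 19.4 %

The forecast, in its own words “dissolution seems fast”, gives 19.5 % of target, partner at 85 % of saturation at 4.0 h, alpha as the best change and 20 % of target after eta.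

    initiator → 2 initiating radical (k = 0.0340 h⁻¹)
    substrate + initiating radical → capped initiator + first chain carrier (k = 38000 M⁻¹ s⁻¹)
    partner + first chain carrier → target + second chain carrier (k = 19000 M⁻¹ s⁻¹)
    substrate + second chain carrier → by-product + first chain carrier (k = 7.90 × 10⁶ M⁻¹ h⁻¹)
    transfer agent + first chain carrier → side product A + idle radical (kL = 9.90 × 10⁶ M⁻¹ h⁻¹)
    2 idle radical → ended radicals (k = 7.70 × 10⁸ M⁻¹ s⁻¹)
    2 first chain carrier → ended chains (k = 5.80 × 10⁷ M⁻¹ s⁻¹)
    solid reagent ⇌ partner, rate k8*(cs8 - [partner]) while solid is left; crystals form when [partner] > cs8 (solubility = 41.0 mM, k = 0.150 h⁻¹)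
    substrate → decomposition product (k = 5.10 × 10⁻⁵ h⁻¹)
    substrate + target → side product B (k = 8.80 M⁻¹ h⁻¹)

The flask gives 20.9 % of target, partner at 30.7 % of saturation at 4.0 h, alpha as the best change with a gain of 8.3 points against 4.4 points for eta, and 25.2 % of target after eta, so partner stood lower than the forecast's 85 %. In the flask substrate falls under a fiftieth of its charge by 16.6 h, and target stands at 20.9 % at 20.0 h and 20.9 % at 80.0 h, a level 1.5 points above the estimate from n. Carried from the midnight run to 0.012 M of transfer agent, n gives 27.1 %, and that neighbour flask holds 26.1 %.

The numbers in the tables are calculated from invented constants.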